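**Retrosynthetic overview**

- The only ring, the dihydropyranone O1–C2–C3–C4–C5–C6, is disconnected at C2–C3, C5–C6 and O1–C2 into three components: carbon monoxide (C2), a 1-(tigloyloxy)allyl unit (C3–C4–C5, tiglate already on the C5 oxygen) and (2E,4S,5S)-4,5-diacetoxyhex-2-enal (C6, O1 and the whole side chain). The ring is formed last.
- Forward: palladium-catalysed carbonylation of 3-chloroprop-1-enyl tiglate gives a 4-tigloyloxy vinylketene; a chiral amine turns it into a dienolate that undergoes a hetero-[4+2] with the enal, setting C5 and C6 (cis) in the same operation.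
- Enabling feature: ring atoms C2(=O)–C3=C4–C5(O-acyl) are the skeleton of a vinylketene whose enol-ester oxygen sits on C5, and O1–C6 is an aldehyde carbonyl, so the 5-acyloxy α,β-unsaturated δ-lactone is a latent ketene-diene/aldehyde cycloadduct.
- The enal is the acetylated Perlin aldehyde of 3,4-di-O-acetyl-L-fucal (sugar C4 and C5 become the two side-chain stereocentres); the allyl component comes from acrolein and tigloyl chloride.

Key step: step 4

Assumption: either O-trimethylsilylquinine or O-trimethylsilylquinidine is taken to deliver the dienolate face that sets C6 as S; which of the two pseudoenantiomers does so is not asserted.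

**Step 1**
Reactants: 1 3,4-di-O-acetyl-L-fucal
Product: 2 (2E,4S,5S)-4-acetoxy-5-hydroxyhex-2-enal
Conditions: HgSO4 (2 mol %), 5 mM aq. H2SO4, 1,4-dioxane, rt
Reagents that add atoms: water, O
Why: Perlin hydrolysis, in which mercury-assisted hydration of the glycal enol ether, opening of the hemiacetal and β-elimination of the 3-acetate should give the (E)-enal, while sugar C4 and C5 are untouched and become the (4S,5S) centres of 2 (no new stereocentre).

**Step 2**
Reactants: 2 (2E,4S,5S)-4-acetoxy-5-hydroxyhex-2-enal
Product: 3 (2E,4S,5S)-4,5-diacetoxyhex-2-enal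
Conditions: Ac2O, pyridine, DMAP (cat.), CH2Cl2, 0 °C
Reagents that add atoms: acetic anhydride, CC(=O)OC(C)=O
Why: Standard O-acetylation of the secondary alcohol under mild base, which the enal and the γ-acetate should tolerate at 0 °C; an acetyl shift between O4 and O5 in step 1 would be of no consequence because both oxygens end up acetylated.

**Step 3**
Reactants: 4 acrolein; 5 tigloyl chloride
Product: 6 3-chloroprop-1-en-1-yl (2E)-2-methylbut-2-enoate (E/Z mixture at the enol ester)
Conditions: ZnCl2 (1 mol %), CH2Cl2, −20 °C to rt, then distillation under reduced pressure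
Reagents that add atoms: none
Why: ZnCl2-catalysed addition of an acyl chloride to acrolein, a known way to 3-halopropenyl esters (α-chloroallyl ester first, then allylic chloride shift to the conjugate adduct); no stereocentre is formed and the enol-ester geometry does not matter for step 4.

**Step 4**
Reactants: 3 (2E,4S,5S)-4,5-diacetoxyhex-2-enal; 6 3-chloroprop-1-en-1-yl (2E)-2-methylbut-2-enoate; 7 carbon monoxide
Product: 9 (5S,6S)-6-[(1E,3S,4S)-3,4-diacetoxypent-1-en-1-yl]-5-[(2E)-2-methylbut-2-enoyloxy]-5,6-dihydro-2H-pyran-2-one (target), via 4-tigloyloxy vinylketene 8 (not isolated)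
Conditions: Pd(OAc)2 (5 mol %), PPh3 (15 mol %), CO (20 bar), O-trimethylsilylquinine or O-trimethylsilylquinidine (20 mol %, whichever delivers the 5S,6S lactone), Er(OTf)3 (10 mol %), iPr2NEt (1.3 equiv), THF, rt, slow addition of 6
Reagents that add atoms: none
Why: Proposed new method: zerovalent palladium (formed in the flask from Pd(OAc)2 and PPh3) ionises the allylic chloride of 6 to a 1-(tigloyloxy)-π-allyl complex on which both enol-ester geometries converge, CO inserts at the unsubstituted terminus, and iPr2NEt-induced dehydropalladation of the β,γ-unsaturated acyl complex releases the (E)-vinylketene 8 at low stationary concentration, which creates the C2–C3 bond. The silylated cinchona catalyst adds to the ketene carbon of 8 to give an s-cis ammonium dienolate that combines with the Er(OTf)3-bound aldehyde of 3 in a hetero-[4+2] cycloaddition, its γ-carbon (C5) bonding to the aldehyde carbon (C6) and the aldehyde oxygen (O1) acylating at C2 with release of the alkaloid. The closest known reaction types are the palladium-catalysed carbonylative [2+2] cycloaddition of allyl halides with imines through vinylketenes and the Lewis acid/Lewis base-catalysed [4+2] cycloaddition of vinylketene-derived ammonium dienolates with aldehydes to 5,6-dihydropyran-2-ones; their merger in one flask is the new element. The single ring (O1–C2–C3–C4–C5–C6) closes in a [4+2] mode or, if the event is stepwise, by vinylogous aldol addition followed by 6-exo-trig lactonisation onto the acylammonium carbon. C5 and C6 arise together: the E enol ester (outside) and the endo-placed alkenyl group of the aldehyde (Lewis acid anti to it) should give the 5,6-cis relation, and the dienolate face left open by the quinoline of the catalyst is expected to fix the absolute (5S,6S) sense against the weak bias of the remote side-chain centres. The step needs γ- over α-attack of the dienolate (helped by the oxygen donor on C5 and the cyclic transition state), 1,2- over 1,4-addition to the enal (hard Lewis acid on the carbonyl oxygen) and ionisation of the allylic chloride of 6 in preference to the allylic acetate and lactone C–O bonds (far faster oxidative addition of the chloride at room temperature under CO).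

**Compound list**

1 | 3,4-di-O-acetyl-L-fucal, (2S,3R,4S)-2-methyl-3,4-dihydro-2H-pyran-3,4-diyl diacetate | C[C@@H]1OC=C[C@H](OC(C)=O)[C@@H]1OC(C)=O | starting material
2 | (2E,4S,5S)-4-acetoxy-5-hydroxyhex-2-enal | O=C/C=C/[C@H](OC(C)=O)[C@H](C)O | intermediate
3 | (2E,4S,5S)-4,5-diacetoxyhex-2-enal | O=C/C=C/[C@H](OC(C)=O)[C@H](C)OC(C)=O | intermediate
4 | acrolein (prop-2-enal) | C=CC=O | starting material
5 | tigloyl chloride, (2E)-2-methylbut-2-enoyl chloride | C/C=C(\C)C(=O)Cl | starting material
6 | 3-chloroprop-1-en-1-yl (2E)-2-methylbut-2-enoate (E/Z mixture at the enol ester) | C/C=C(\C)C(=O)OC=CCCl | intermediate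
7 | carbon monoxide | [C-]#[O+] | starting material
8 | (1E)-4-oxobuta-1,3-dien-1-yl (2E)-2-methylbut-2-enoate (4-tigloyloxy vinylketene) | C/C=C(\C)C(=O)O/C=C/C=C=O | intermediate
9 | (5S,6S)-6-[(1E,3S,4S)-3,4-diacetoxypent-1-en-1-yl]-5-[(2E)-2-methylbut-2-enoyloxy]-5,6-dihydro-2H-pyran-2-one | C/C=C(\C)C(=O)O[C@H]1C=CC(=O)O[C@H]1/C=C/[C@H](OC(C)=O)[C@H](C)OC(C)=O | target

Total step count: 4. Longest linear sequence: 3 steps (steps 1, 2 and 4).

**Steps most likely to fail**

Step 4 (proposed new method). What may go wrong:
- α- instead of γ-attack of the ammonium dienolate, leading to β-lactone formation;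
- insufficient cis or facial selectivity in the cycloaddition;
- C-allylation of the dienolate by the π-allyl complex;
- ionisation of the allylic acetate of the aldehyde, or of the allylic C5–O bond of the product, by zerovalent palladium, with elimination toward a 2-pyrone.

The fallback uses known chemistry, sets out from 3 and returns at 9. Aldehyde 3 is treated with [(Z)-γ-(methoxymethoxy)allyl]diisopinocampheylborane, made from allyl methoxymethyl ether, s-BuLi, (+)-B-methoxydiisopinocampheylborane and BF3·OEt2 (THF, −78 °C, ethanolamine work-up to spare the acetates). This reagent-controlled Re-face syn-alkoxyallylboration should give (3S,4S,5E,7S,8S)-4-hydroxy-3-(methoxymethoxy)nona-1,5-diene-7,8-diyl diacetate F1. Acylation with acryloyl chloride (iPr2NEt, CH2Cl2, 0 °C) should give (3S,4S,5E,7S,8S)-7,8-diacetoxy-3-(methoxymethoxy)nona-1,5-dien-4-yl prop-2-enoate F2. Ring-closing metathesis (second-generation Grubbs catalyst, RuCl2(=CHPh)(PCy3)(H2IMes), CH2Cl2, 40 °C) should close the lactone (2S,3S,4E)-5-[(2S,3S)-3-(methoxymethoxy)-6-oxo-3,6-dihydro-2H-pyran-2-yl]pent-4-ene-2,3-diyl diacetate F3. Cleavage of the MOM ether (Me3SiBr, CH2Cl2, −30 °C) should free (2S,3S,4E)-5-[(2S,3S)-3-hydroxy-6-oxo-3,6-dihydro-2H-pyran-2-yl]pent-4-ene-2,3-diyl diacetate F4, and esterification with 5 (pyridine, DMAP, CH2Cl2, 0 °C) should give 9.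

Step 3. What may go wrong: polymerisation of acrolein under Lewis acid, addition of HCl to the tigloyl double bond, and loss of the labile enol ester on distillation. The fallback sets out from 4 and returns at 8. Acrolein 4 is condensed with tiglic anhydride (FeCl3, 1 mol %, 0 °C) to the geminal diester prop-2-ene-1,1-diyl bis[(2E)-2-methylbut-2-enoate] F5. Zerovalent palladium ionises such acylals to the same 1-(tigloyloxy)-π-allyl complex, so F5 takes the place of 6 in step 4 and the route is rejoined at vinylketene 8, with a tiglate leaving in place of chloride.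

Step 1. What may go wrong: acetyl migration and over-hydrolysis in the aqueous acid, and stalling before the cis-to-trans isomerisation of the enal is complete. The fallback is mercury-free, sets out from 1 and returns at 2. Heating 1 in water/1,4-dioxane (80 °C) should bring about a Ferrier-type allylic hydrolysis to the 2,3-unsaturated lactol (2S,3S)-6-hydroxy-2-methyl-3,6-dihydro-2H-pyran-3-yl acetate F6. Brief treatment with pyridine at rt should then open the ring and isomerise the cis-enal to the trans-enal 2.

**Further compounds**

F1 | step 4 | (3S,4S,5E,7S,8S)-4-hydroxy-3-(methoxymethoxy)nona-1,5-diene-7,8-diyl diacetate | COCO[C@@H](C=C)[C@@H](O)/C=C/[C@H](OC(C)=O)[C@H](C)OC(C)=O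
F2 | step 4 | (3S,4S,5E,7S,8S)-7,8-diacetoxy-3-(methoxymethoxy)nona-1,5-dien-4-yl prop-2-enoate | COCO[C@@H](C=C)[C@@H](OC(=O)C=C)/C=C/[C@H](OC(C)=O)[C@H](C)OC(C)=O
F3 | step 4 | (2S,3S,4E)-5-[(2S,3S)-3-(methoxymethoxy)-6-oxo-3,6-dihydro-2H-pyran-2-yl]pent-4-ene-2,3-diyl diacetate | COCO[C@H]1C=CC(=O)O[C@H]1/C=C/[C@H](OC(C)=O)[C@H](C)OC(C)=O
F4 | step 4 | (2S,3S,4E)-5-[(2S,3S)-3-hydroxy-6-oxo-3,6-dihydro-2H-pyran-2-yl]pent-4-ene-2,3-diyl diacetate | O[C@H]1C=CC(=O)O[C@H]1/C=C/[C@H](OC(C)=O)[C@H](C)OC(C)=O
F5 | step 3 | prop-2-ene-1,1-diyl bis[(2E)-2-methylbut-2-enoate] | C/C=C(\C)C(=O)OC(C=C)OC(=O)/C(C)=C/C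
F6 | step 1 | (2S,3S)-6-hydroxy-2-methyl-3,6-dihydro-2H-pyran-3-yl acetate | C[C@@H]1OC(O)C=C[C@@H]1OC(C)=O
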